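**Assumption:** the target SMILES has no stereodescriptors, and the molecule has no stereocentre and no stereogenic axis (each biaryl bond carries a symmetric 2,4,6-trihydroxyphenyl ring), so it is achiral and no stereocontrol is needed. Rings are lettered A (3,5-dihydroxyphenoxy), B (central), C (inner arm), D (outer arm, biaryl) and E (C-linked phloroglucinol).

## Retrosynthetic overview

1. Target 14 ⇐ global O-demethylation of the heptadeca-O-methyl ether 13.
2. 13 ⇐ twofold D–E biaryl bond formation as the last skeletal event: each ring-D phenol of 11 is oxidised to an electrophilic phenoxenium (aryl enolonium) equivalent and trapped by 1,3,5-trimethoxybenzene.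
3. 11 ⇐ Dakin oxidation of dialdehyde 9 ⇐ double Ullmann C–O coupling of dibromide 7 with syringaldehyde (C–O–D ethers; CHO is the masked ring-D hydroxyl).
4. 7 ⇐ Chan–Lam arylation (A–O–B) of phenol 5 ⇐ Dakin oxidation of aldehyde 3 ⇐ double SNAr of 2,6-difluoro-4-methoxybenzaldehyde with 4-bromo-2,6-dimethoxyphenol (B–O–C ethers).
5. No ring is constructed: all seven benzene rings are bought and joined in the order B + 2 C, then A, then 2 D, then 2 E.

## Route

Step 1
Reactants: 1 2,6-difluoro-4-methoxybenzaldehyde; 2 4-bromo-2,6-dimethoxyphenol (2.3 equiv)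
Product: 3 2,6-bis(4-bromo-2,6-dimethoxyphenoxy)-4-methoxybenzaldehyde
Conditions: Cs2CO3 (3 equiv), DMSO, 100 °C, Ar
Reagents that add atoms: none
Why: Twofold nucleophilic aromatic substitution (SNAr) in which both fluorides ortho to the formyl group are displaced by the hindered phenoxide, the aryl bromides being inert; no stereocentre is formed.

Step 2
Reactants: 3 2,6-bis(4-bromo-2,6-dimethoxyphenoxy)-4-methoxybenzaldehyde
Product: 5 2,6-bis(4-bromo-2,6-dimethoxyphenoxy)-4-methoxyphenol, via aryl formate 4 (not isolated)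
Conditions: mCPBA (1.5 equiv), CH2Cl2, 0 °C to rt; then K2CO3 (cat.), MeOH, rt
Reagents that add atoms: mCPBA (3-chloroperoxybenzoic acid), O=C(OO)c1cccc(Cl)c1
Why: Dakin-type Baeyer–Villiger oxidation, in which the electron-rich ring carrying two ortho aryloxy groups and a para methoxy group migrates in preference to hydride, and the formate is removed by methanolysis to give the ring-B phenol with its para oxygen already capped as OMe.

Step 3
Reactants: 5 2,6-bis(4-bromo-2,6-dimethoxyphenoxy)-4-methoxyphenol; 6 3,5-dimethoxyphenylboronic acid (3 equiv)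
Product: 7 1,3-bis(4-bromo-2,6-dimethoxyphenoxy)-2-(3,5-dimethoxyphenoxy)-5-methoxybenzene
Conditions: Cu(OAc)2 (30 mol %), pyridine (5 equiv), 4 Å MS, CH2Cl2, O2 (balloon), rt to 40 °C
Reagents that add atoms: none
Why: Chan–Lam–Evans oxidative O-arylation, which runs at room temperature under divalent copper and therefore leaves both aryl bromides untouched while installing ring A on the flanked phenol.

Step 4
Reactants: 7 1,3-bis(4-bromo-2,6-dimethoxyphenoxy)-2-(3,5-dimethoxyphenoxy)-5-methoxybenzene; 8 syringaldehyde (4-hydroxy-3,5-dimethoxybenzaldehyde, 3 equiv)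
Product: 9 1,3-bis[4-(4-formyl-2,6-dimethoxyphenoxy)-2,6-dimethoxyphenoxy]-2-(3,5-dimethoxyphenoxy)-5-methoxybenzene
Conditions: CuI (20 mol %), picolinic acid (40 mol %), K3PO4 (4 equiv), DMSO, 100 °C, Ar
Reagents that add atoms: none
Why: Twofold ligand-accelerated Ullmann diaryl ether coupling at the two unhindered C–Br positions (each flanked by hydrogens), using conditions developed for di-ortho-substituted phenols; 7 has no free OH that could compete.

Step 5
Reactants: 9 1,3-bis[4-(4-formyl-2,6-dimethoxyphenoxy)-2,6-dimethoxyphenoxy]-2-(3,5-dimethoxyphenoxy)-5-methoxybenzene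
Product: 11 1,3-bis[4-(4-hydroxy-2,6-dimethoxyphenoxy)-2,6-dimethoxyphenoxy]-2-(3,5-dimethoxyphenoxy)-5-methoxybenzene, via bis(aryl formate) 10 (not isolated)
Conditions: mCPBA (3 equiv), CH2Cl2, 0 °C to rt; then K2CO3 (cat.), MeOH (degassed), rt
Reagents that add atoms: mCPBA (3-chloroperoxybenzoic acid), O=C(OO)c1cccc(Cl)c1
Why: Twofold Dakin-type Baeyer–Villiger oxidation of the 4-aryloxy-3,5-dimethoxybenzaldehyde units (the same pattern as 3,4,5-trimethoxybenzaldehyde, which undergoes aryl migration cleanly), followed by formate methanolysis, unmasking the only two free phenols of the molecule on rings D.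

Step 6
Reactants: 11 1,3-bis[4-(4-hydroxy-2,6-dimethoxyphenoxy)-2,6-dimethoxyphenoxy]-2-(3,5-dimethoxyphenoxy)-5-methoxybenzene; 12 1,3,5-trimethoxybenzene (20 equiv)
Product: 13 1,3-bis{4-[4-hydroxy-2,6-dimethoxy-3-(2,4,6-trimethoxyphenyl)phenoxy]-2,6-dimethoxyphenoxy}-2-(3,5-dimethoxyphenoxy)-5-methoxybenzene
Conditions: PhI(OAc)2 (2.2 equiv, added over 1 h as an HFIP solution), HFIP (0.01 M in 11), −20 to 0 °C, Ar
Reagents that add atoms: none
Why: Proposed new method: a twofold, late-stage dehydrogenative phenol–arene cross-coupling in which each ring-D phenol is oxidised at oxygen by the trivalent iodine reagent in non-nucleophilic HFIP, so that its ortho carbon (normally nucleophilic) becomes the electrophilic terminus of a para-aryloxy-stabilised phenoxenium (aryl enolonium) equivalent, is attacked by the nucleophilic ring carbon of 12 and rearomatises by proton loss; the two ortho positions of each ring D are equivalent so there is one regiochemical outcome and no stereocentre, and the closest known reaction types are the hypervalent-iodine (Kita-type) oxidative phenol–arene cross-coupling and the acid-promoted arylation of quinone monoacetals alpha to the carbonyl.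

Step 7
Reactants: 13 1,3-bis{4-[4-hydroxy-2,6-dimethoxy-3-(2,4,6-trimethoxyphenyl)phenoxy]-2,6-dimethoxyphenoxy}-2-(3,5-dimethoxyphenoxy)-5-methoxybenzene
Product: 14 CNP0227063.0, 3,5-bis{4-[2,4,6-trihydroxy-3-(2,4,6-trihydroxyphenyl)phenoxy]-2,6-dihydroxyphenoxy}-4-(3,5-dihydroxyphenoxy)phenol
Conditions: BBr3 (40 equiv, 1 M in CH2Cl2), CH2Cl2, −78 °C to rt, 24 h; then H2O, 0 °C; Sephadex LH-20 then RP-HPLC under Ar
Reagents that add atoms: none
Why: Global Lewis-acid O-demethylation of all 17 aryl methyl ethers by bromide attack at the methyl carbons, which the diaryl ether and biaryl bonds (no sp3 carbon on oxygen) survive; the product is achiral.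

## Compound list

1 | 2,6-difluoro-4-methoxybenzaldehyde | COc1cc(F)c(C=O)c(F)c1 | starting material
2 | 4-bromo-2,6-dimethoxyphenol | COc1cc(Br)cc(OC)c1O | starting material
3 | 2,6-bis(4-bromo-2,6-dimethoxyphenoxy)-4-methoxybenzaldehyde | COc1cc(Oc2c(OC)cc(Br)cc2OC)c(C=O)c(Oc2c(OC)cc(Br)cc2OC)c1 | intermediate
4 | 2,6-bis(4-bromo-2,6-dimethoxyphenoxy)-4-methoxyphenyl formate | COc1cc(Oc2c(OC)cc(Br)cc2OC)c(OC=O)c(Oc2c(OC)cc(Br)cc2OC)c1 | intermediate
5 | 2,6-bis(4-bromo-2,6-dimethoxyphenoxy)-4-methoxyphenol | COc1cc(Oc2c(OC)cc(Br)cc2OC)c(O)c(Oc2c(OC)cc(Br)cc2OC)c1 | intermediate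
6 | 3,5-dimethoxyphenylboronic acid | COc1cc(OC)cc(B(O)O)c1 | starting material
7 | 1,3-bis(4-bromo-2,6-dimethoxyphenoxy)-2-(3,5-dimethoxyphenoxy)-5-methoxybenzene | COc1cc(OC)cc(Oc2c(Oc3c(OC)cc(Br)cc3OC)cc(OC)cc2Oc2c(OC)cc(Br)cc2OC)c1 | intermediate
8 | syringaldehyde (4-hydroxy-3,5-dimethoxybenzaldehyde) | COc1cc(C=O)cc(OC)c1O | starting material
9 | 1,3-bis[4-(4-formyl-2,6-dimethoxyphenoxy)-2,6-dimethoxyphenoxy]-2-(3,5-dimethoxyphenoxy)-5-methoxybenzene | COc1cc(OC)cc(Oc2c(Oc3c(OC)cc(Oc4c(OC)cc(C=O)cc4OC)cc3OC)cc(OC)cc2Oc2c(OC)cc(Oc3c(OC)cc(C=O)cc3OC)cc2OC)c1 | intermediate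
10 | 1,3-bis[4-(4-formyloxy-2,6-dimethoxyphenoxy)-2,6-dimethoxyphenoxy]-2-(3,5-dimethoxyphenoxy)-5-methoxybenzene | COc1cc(OC)cc(Oc2c(Oc3c(OC)cc(Oc4c(OC)cc(OC=O)cc4OC)cc3OC)cc(OC)cc2Oc2c(OC)cc(Oc3c(OC)cc(OC=O)cc3OC)cc2OC)c1 | intermediate
11 | 1,3-bis[4-(4-hydroxy-2,6-dimethoxyphenoxy)-2,6-dimethoxyphenoxy]-2-(3,5-dimethoxyphenoxy)-5-methoxybenzene | COc1cc(OC)cc(Oc2c(Oc3c(OC)cc(Oc4c(OC)cc(O)cc4OC)cc3OC)cc(OC)cc2Oc2c(OC)cc(Oc3c(OC)cc(O)cc3OC)cc2OC)c1 | intermediate
12 | 1,3,5-trimethoxybenzene | COc1cc(OC)cc(OC)c1 | starting material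
13 | 1,3-bis{4-[4-hydroxy-2,6-dimethoxy-3-(2,4,6-trimethoxyphenyl)phenoxy]-2,6-dimethoxyphenoxy}-2-(3,5-dimethoxyphenoxy)-5-methoxybenzene (heptadeca-O-methyl ether of the target) | COc1cc(OC)cc(Oc2c(Oc3c(OC)cc(Oc4c(OC)cc(O)c(-c5c(OC)cc(OC)cc5OC)c4OC)cc3OC)cc(OC)cc2Oc2c(OC)cc(Oc3c(OC)cc(O)c(-c4c(OC)cc(OC)cc4OC)c3OC)cc2OC)c1 | intermediate
14 | CNP0227063.0, 3,5-bis{4-[2,4,6-trihydroxy-3-(2,4,6-trihydroxyphenyl)phenoxy]-2,6-dihydroxyphenoxy}-4-(3,5-dihydroxyphenoxy)phenol | Oc1cc(O)cc(Oc2c(Oc3c(O)cc(Oc4c(O)cc(O)c(-c5c(O)cc(O)cc5O)c4O)cc3O)cc(O)cc2Oc2c(O)cc(Oc3c(O)cc(O)c(-c4c(O)cc(O)cc4O)c3O)cc2O)c1 | target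

## Step count and risk

Total step count: 7. Longest linear sequence: 7 steps (1 → 3 → 5 → 7 → 9 → 11 → 13 → 14; compounds 2, 6, 8 and 12 are bought).

The three steps most likely to fail:

**Step 6 (twofold oxidative biaryl coupling).** The risks are oxidative loss of the para aryloxy group (quinone formation if any water or alcohol is present), a second arylation at the remaining ortho position, condensation of PhI(OAc)2 with 12 to an iodonium salt, and phenol homocoupling. Fallback, setting out from 11 and coming back at 13: ortho-monobrominate each ring-D phenol with NBS (2.0 equiv) and catalytic i-Pr2NH in CH2Cl2 at −78 to 0 °C, which directs bromine ortho to the free OH, to give 1,3-bis[4-(3-bromo-4-hydroxy-2,6-dimethoxyphenoxy)-2,6-dimethoxyphenoxy]-2-(3,5-dimethoxyphenoxy)-5-methoxybenzene F1. Then join F1 to commercial (2,4,6-trimethoxyphenyl)boronic acid by Suzuki–Miyaura coupling with Pd(OAc)2, SPhos and K3PO4 in toluene/H2O at 90 °C, which gives 13.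

**Step 4 (double Ullmann coupling with syringaldehyde).** The phenoxide of 8 is both di-ortho-substituted and deactivated by the para formyl group, so conversion at the second bromide may stall or hydrodebromination may compete. Fallback, setting out from 7 and coming back at 9: Miyaura borylation of 7 with B2pin2, Pd(dppf)Cl2 and KOAc in dioxane at 90 °C gives 1,3-bis[2,6-dimethoxy-4-(4,4,5,5-tetramethyl-1,3,2-dioxaborolan-2-yl)phenoxy]-2-(3,5-dimethoxyphenoxy)-5-methoxybenzene F2. F2 is then coupled with 8 under Chan–Lam–Evans conditions (Cu(OAc)2, pyridine, B(OH)3 additive, 4 Å MS, MeCN, air, 70 °C), reversing the roles so that ring C is the boron partner, to give 9.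

**Step 3 (Chan–Lam arylation of the doubly flanked phenol 5).** The hydroxyl sits between two bulky 2,6-dimethoxyaryloxy groups and the phenol is an oxidisable hydroquinone monoether, so slow coupling and oxidation to the quinone are the likely failure modes. Fallback, setting out from 5 and coming back at 7: prepare in one pot from commercial 1-iodo-3,5-dimethoxybenzene (mCPBA, TsOH·H2O, MeCN, 55 °C, then 12) the salt (3,5-dimethoxyphenyl)(2,4,6-trimethoxyphenyl)iodonium 4-methylbenzenesulfonate F3. Then arylate 5 with F3 without metal (K2CO3, toluene, 55 °C); the trimethoxyphenyl group acts as the non-transferred ligand and the aryl bromides are untouched, giving 7.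

## Further compounds

F1 | step 6 | 1,3-bis[4-(3-bromo-4-hydroxy-2,6-dimethoxyphenoxy)-2,6-dimethoxyphenoxy]-2-(3,5-dimethoxyphenoxy)-5-methoxybenzene | COc1cc(OC)cc(Oc2c(Oc3c(OC)cc(Oc4c(OC)cc(O)c(Br)c4OC)cc3OC)cc(OC)cc2Oc2c(OC)cc(Oc3c(OC)cc(O)c(Br)c3OC)cc2OC)c1
F2 | step 4 | 1,3-bis[2,6-dimethoxy-4-(4,4,5,5-tetramethyl-1,3,2-dioxaborolan-2-yl)phenoxy]-2-(3,5-dimethoxyphenoxy)-5-methoxybenzene | COc1cc(OC)cc(Oc2c(Oc3c(OC)cc(B4OC(C)(C)C(C)(C)O4)cc3OC)cc(OC)cc2Oc2c(OC)cc(B3OC(C)(C)C(C)(C)O3)cc2OC)c1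
F3 | step 3 | (3,5-dimethoxyphenyl)(2,4,6-trimethoxyphenyl)iodonium 4-methylbenzenesulfonate | COc1cc(OC)cc([I+]c2c(OC)cc(OC)cc2OC)c1.Cc1ccc(cc1)S(=O)(=O)[O-]
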